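**Retrosynthetic overview**

1. Feature: target 17 is a bicyclo[3.3.1]nonane-2,4,9-trione. Ring A (C1–C2–C3–C4–C5–C9) is a dearomatised aroylphloroglucinol. Ring B (C1, C8, C7, C6, C5, C9) contains C6–C7–C8(CH3)2, a former prenyl group of C5 that carries the geranyl group on C7 and is tied through C8 to the enol carbon C1.
2. Key disconnection: C7–C1′ (geranyl) and C1–C8 are cut together, giving the achiral gem-diprenyl trione 10 and geranyl diphosphate 15. One enzymatic geranyl transfer with cyclisation closes ring B last and sets C1, C5 and C7.
3. 10 comes from its aryl O-allyl ether 9. 9 is built from aroylphloroglucinol 5 by three successive C-prenylations (7, 8, 9), the last one dearomatising ring A. 5 comes from phloroglucinol 3 and nitrile 2 by a Hoesch acylation.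
4. 15 comes from geraniol 11 through geranyl chloride 13.

Key step: step 9

Remark: the enolised tricarbonyl units of 9, 10 and 17 are rapidly interconverting tautomers, and each is drawn as one of them (17 as in the given structure). Atom numbers C1–C9 are those of the bicyclo[3.3.1]nonane of 17 and are used for the same atoms in 10 and 16; C1′ is the CH2 of the geranyl group.

**Route**

Step 1
Reactants: 1 3-hydroxybenzonitrile
Product: 2 3-(prop-2-en-1-yloxy)benzonitrile
Conditions: allyl bromide, K2CO3, acetone, reflux
Reagents that add atoms: allyl bromide, C=CCBr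
Why: Williamson ether synthesis on the only acidic site of 1 with an unhindered allylic bromide; the allyl ether should survive the acid of step 2 and the aqueous base of steps 3 to 5 and keeps this phenol from being O-prenylated there.

Step 2
Reactants: 2 3-(prop-2-en-1-yloxy)benzonitrile; 3 phloroglucinol
Product: 5 [3-(prop-2-en-1-yloxy)phenyl](2,4,6-trihydroxyphenyl)methanone, via ketiminium chloride 4 (not isolated)
Conditions: ZnCl2, HCl (g), Et2O, 0 °C; then H2O, 100 °C
Reagents that add atoms: water, O
Why: Houben–Hoesch acylation, in which the HCl-activated nitrile (assisted by ZnCl2) is attacked by the very electron-rich phloroglucinol ring, the ketiminium salt 4 deactivates the ring against a second acylation, and hot water hydrolyses it to the ketone while the aryl allyl ether is inert to dilute acid.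

Step 3
Reactants: 5 [3-(prop-2-en-1-yloxy)phenyl](2,4,6-trihydroxyphenyl)methanone; 6 prenyl bromide (1.0 equiv, added slowly)
Product: 7 [3-(prop-2-en-1-yloxy)phenyl][2,4,6-trihydroxy-3-(3-methylbut-2-en-1-yl)phenyl]methanone
Conditions: KOH (2 equiv), H2O, 0 °C, N2; then 1 M HCl; chromatography (unreacted 5 recycled)
Reagents that add atoms: none
Why: C-alkylation of the ambident acylphloroglucinol anion by an allylic bromide in water (C-prenylation of a phenolate), where hydrogen bonding to the oxygens favours attack through carbon; the two free ring positions of 5 are equivalent, so only one monoprenyl isomer can form, and holding 6 to one equivalent limits a second alkylation; no stereocentre is formed.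

Step 4
Reactants: 7 the monoprenyl ketone; 6 prenyl bromide (1.05 equiv)
Product: 8 [3-(prop-2-en-1-yloxy)phenyl][2,4,6-trihydroxy-3,5-bis(3-methylbut-2-en-1-yl)phenyl]methanone
Conditions: KOH (2 equiv), H2O, 0 °C, N2; then 1 M HCl
Reagents that add atoms: none
Why: The same phenolate C-alkylation at the one remaining unsubstituted ring carbon, which should react faster than the prenyl-bearing carbon because substitution there restores the aromatic ring, giving the symmetric 3,5-diprenyl ketone (the deoxyhumulone-type pattern); no stereocentre is formed.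

Step 5
Reactants: 8 the diprenyl ketone; 6 prenyl bromide (1.1 equiv)
Product: 9 3,5-dihydroxy-4,6,6-tris(3-methylbut-2-en-1-yl)-2-[3-(prop-2-en-1-yloxy)benzoyl]cyclohexa-2,4-dien-1-one (achiral)
Conditions: KOH (2.1 equiv), MeOH–H2O (1:1), 0 °C, N2; then cold dilute HCl to pH 3–4
Reagents that add atoms: none
Why: Alkylative dearomatisation (the lupulone-type C-alkylation), in which the anion of 8, with no free ring position left, is alkylated in a protic medium at one of its two equivalent prenyl-bearing carbons; the product cannot rearomatise and stays as the acidic enolised β-triketone, whose anion resists a fourth alkylation, and the new quaternary carbon carries two identical prenyl groups, so no stereocentre is formed.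

Step 6
Reactants: 9 3,5-dihydroxy-4,6,6-tris(3-methylbut-2-en-1-yl)-2-[3-(prop-2-en-1-yloxy)benzoyl]cyclohexa-2,4-dien-1-one
Product: 10 3,5-dihydroxy-2-(3-hydroxybenzoyl)-4,6,6-tris(3-methylbut-2-en-1-yl)cyclohexa-2,4-dien-1-one (enol form of 2-(3-hydroxybenzoyl)-4,6,6-triprenylcyclohexane-1,3,5-trione, achiral)
Conditions: Pd(PPh3)4 (5 mol %), morpholine (10 equiv), THF, rt, Ar; pH 4 buffer work-up
Reagents that add atoms: none
Why: Tsuji–Trost deallylation, in which zerovalent palladium ionises the aryl allyl ether to a π-allyl complex and the phenoxide, excess morpholine takes up the allyl group, and the C-bound prenyl groups, which carry no leaving group, are not touched.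

Step 7
Reactants: 11 geraniol
Product: 13 geranyl chloride, (2E)-1-chloro-3,7-dimethylocta-2,6-diene, via geranyl methanesulfonate 12 (not isolated)
Conditions: MsCl, 2,4,6-collidine, LiCl, DMF, 0 °C
Reagents that add atoms: lithium chloride, [Li+].[Cl-]
Why: Mesylation of the primary allylic alcohol and SN2 displacement of the mesylate by chloride in DMF at 0 °C, conditions that should give the allylic chloride without allylic transposition or loss of the E geometry.

Step 8
Reactants: 13 geranyl chloride
Product: 15 geranyl diphosphate as its trisammonium salt, via tetrabutylammonium geranyl diphosphate 14 (not isolated)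
Conditions: (n-Bu4N)3HP2O7, MeCN, rt; then Dowex 50W-X8 (ammonium form), aq NH4HCO3/i-PrOH; cellulose chromatography, lyophilisation
Reagents that add atoms: tris(tetrabutylammonium) hydrogen diphosphate, CCCC[N+](CCCC)(CCCC)CCCC.CCCC[N+](CCCC)(CCCC)CCCC.CCCC[N+](CCCC)(CCCC)CCCC.OP(=O)([O-])OP(=O)([O-])[O-]; ammonium bicarbonate, [NH4+].OC(=O)[O-]
Why: SN2 displacement of the primary allylic chloride by the organic-soluble hydrogen diphosphate trianion in dry MeCN (a standard diphosphorylation of allylic halides), followed by cation exchange to the water-soluble ammonium salt that prenyltransferases accept; the E alkene is not involved.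

Step 9
Reactants: 10 the gem-diprenyl trione; 15 geranyl diphosphate (trisammonium salt, 1.5 equiv)
Product: 17 (1S,5S,7S)-7-[(2E)-3,7-dimethylocta-2,6-dien-1-yl]-4-hydroxy-3-(3-hydroxybenzoyl)-8,8-dimethyl-1,5-bis(3-methylbut-2-en-1-yl)bicyclo[3.3.1]non-3-ene-2,9-dione, via C8 carbocation 16 (not isolated)
Conditions: engineered membrane-bound aromatic prenyltransferase (yeast microsomes), MgCl2 (10 mM), Tris-HCl pH 7.5, DTT, 2% DMSO, 30 °C, Ar; EtOAc extraction, chromatography
Reagents that add atoms: none
Why: Proposed new method: a membrane-bound aromatic prenyltransferase ionises 15 with the help of magnesium ions to the geranyl cation, the C7=C8 alkene of one of the two C5 prenyl groups of 10 attacks C1′, and the tertiary C8 cation 16 is captured by the enol carbon C1, loss of the enol proton then giving the C9 ketone. The closest known reaction type is the prenyltransferase step of hyperforin-type biosynthesis, where dimethylallyl diphosphate is added to a side-chain alkene of a gem-dialkylated acylphloroglucinol and the cation closes the same bicyclo[3.3.1] ring; the geranyl donor, the prenyl acceptor alkene and the 3-hydroxybenzoyl group are new, so the enzyme must be found in plants that make 7-geranyl benzophenone-derived bicycles of this kind or evolved from a hyperforin-pathway enzyme. Ring B (C1, C8, C7, C6, C5, C9) closes in a 6-endo-trig mode with respect to the C7=C8 alkene, by C-alkylation of the C1=C9 enol. C5 is set by the choice of the active site between the two enantiotopic prenyl groups, C1 follows from C5 because C8 can reach C1 only on the face of ring A on which the reacting prenyl group stands, and C7 is set by anti addition of C1′ and C1 across the alkene from a boat-like fold of the C5–C6–C7=C8 chain, which puts the geranyl group on the face of ring B that carries C2 and C4 (a chair-like fold would give the C7 epimer). The step needs geranyl transfer to C7 in preference to C1, C3 or the enol oxygens, and capture of the cation by C1 in preference to the aroyl-bearing C3 or an enol oxygen. The substrate helps only in that C1 is the more electron-rich enol carbon and in that it is achiral and offers no bias of its own, so every stereochemical choice rests with the enzyme.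

**Compound list**

1 | 3-hydroxybenzonitrile | N#Cc1cccc(O)c1 | starting material
2 | 3-(prop-2-en-1-yloxy)benzonitrile | N#Cc1cccc(OCC=C)c1 | intermediate
3 | phloroglucinol (benzene-1,3,5-triol) | Oc1cc(O)cc(O)c1 | starting material
4 | [3-(prop-2-en-1-yloxy)phenyl](2,4,6-trihydroxyphenyl)methaniminium chloride | [NH2+]=C(c1cccc(OCC=C)c1)c1c(O)cc(O)cc1O.[Cl-] | intermediate (not isolated)
5 | [3-(prop-2-en-1-yloxy)phenyl](2,4,6-trihydroxyphenyl)methanone | O=C(c1cccc(OCC=C)c1)c1c(O)cc(O)cc1O | intermediate
6 | prenyl bromide (1-bromo-3-methylbut-2-ene) | CC(C)=CCBr | starting material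
7 | [3-(prop-2-en-1-yloxy)phenyl][2,4,6-trihydroxy-3-(3-methylbut-2-en-1-yl)phenyl]methanone | O=C(c1cccc(OCC=C)c1)c1c(O)cc(O)c(CC=C(C)C)c1O | intermediate
8 | [3-(prop-2-en-1-yloxy)phenyl][2,4,6-trihydroxy-3,5-bis(3-methylbut-2-en-1-yl)phenyl]methanone | O=C(c1cccc(OCC=C)c1)c1c(O)c(CC=C(C)C)c(O)c(CC=C(C)C)c1O | intermediate
9 | 3,5-dihydroxy-4,6,6-tris(3-methylbut-2-en-1-yl)-2-[3-(prop-2-en-1-yloxy)benzoyl]cyclohexa-2,4-dien-1-one (achiral) | CC(C)=CCC1=C(O)C(CC=C(C)C)(CC=C(C)C)C(=O)C(C(=O)c2cccc(OCC=C)c2)=C1O | intermediate
10 | 3,5-dihydroxy-2-(3-hydroxybenzoyl)-4,6,6-tris(3-methylbut-2-en-1-yl)cyclohexa-2,4-dien-1-one (enol form of 2-(3-hydroxybenzoyl)-4,6,6-triprenylcyclohexane-1,3,5-trione, achiral) | CC(C)=CCC1=C(O)C(CC=C(C)C)(CC=C(C)C)C(=O)C(C(=O)c2cccc(O)c2)=C1O | intermediate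
11 | geraniol, (2E)-3,7-dimethylocta-2,6-dien-1-ol | CC(C)=CCC/C(C)=C/CO | starting material
12 | geranyl methanesulfonate | CC(C)=CCC/C(C)=C/COS(C)(=O)=O | intermediate (not isolated)
13 | geranyl chloride, (2E)-1-chloro-3,7-dimethylocta-2,6-diene | CC(C)=CCC/C(C)=C/CCl | intermediate
14 | bis(tetrabutylammonium) geranyl hydrogen diphosphate | CC(C)=CCC/C(C)=C/COP(=O)([O-])OP(=O)(O)[O-].CCCC[N+](CCCC)(CCCC)CCCC.CCCC[N+](CCCC)(CCCC)CCCC | intermediate (not isolated)
15 | geranyl diphosphate, trisammonium salt | CC(C)=CCC/C(C)=C/COP(=O)([O-])OP(=O)([O-])[O-].[NH4+].[NH4+].[NH4+] | intermediate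
16 | enzyme-bound tertiary C8 carbocation: 10 with the geranyl group on C7 of one C5 prenyl group, C5 and C7 configured as in 17 | CC(C)=CCC/C(C)=C/C[C@H]([C+](C)C)C[C@]1(CC=C(C)C)C(O)=C(CC=C(C)C)C(O)=C(C(=O)c2cccc(O)c2)C1=O | intermediate (not isolated)
17 | (1S,5S,7S)-7-[(2E)-3,7-dimethylocta-2,6-dien-1-yl]-4-hydroxy-3-(3-hydroxybenzoyl)-8,8-dimethyl-1,5-bis(3-methylbut-2-en-1-yl)bicyclo[3.3.1]non-3-ene-2,9-dione (CNP0290731.1; geranyl on the face of ring B that carries C2 and C4) | CC(C)=CCC/C(C)=C/C[C@H]1C[C@]2(CC=C(C)C)C(=O)[C@@](CC=C(C)C)(C(=O)C(C(=O)c3cccc(O)c3)=C2O)C1(C)C | target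

**Step count**

Total: 9 steps. Longest linear sequence: 7 steps (steps 1, 2, 3, 4, 5, 6, 9); the geranyl branch (steps 7, 8) joins at step 9.

**Steps most likely to fail**

Step 9. The enzyme may fail to turn over with a geranyl donor, may transfer the geranyl group to C1, C3 or an enol oxygen instead of C7, or may close ring B through the chair-like fold and deliver the C7 epimer. The fallback uses known chemistry, sets out from 8 and 13 and comes back to the route at 17. It puts the geranyl group and the C7 centre in place before ring closure and makes the C8 cation by protonating an isopropenyl group.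

(R)-4-Benzyloxazolidin-2-one is N-acylated (n-BuLi, 3-methylbut-2-enoyl chloride, THF, −78 °C) to (4R)-4-benzyl-3-(3-methylbut-2-enoyl)-1,3-oxazolidin-2-one F1. F1 is deprotonated at a γ-methyl group with NaN(SiMe3)2 in THF at −78 °C, and the dienolate is alkylated at its α-carbon with 13 (catalytic Bu4NI). This Evans alkylation, anti to the benzyl group, should give the deconjugated (4R)-4-benzyl-3-[(2R,4E)-5,9-dimethyl-2-(prop-1-en-2-yl)deca-4,8-dienoyl]-1,3-oxazolidin-2-one F2; the sense of induction would be confirmed at the next compound. LiBH4 (THF, 0 °C) removes the auxiliary and should give (2R,4E)-5,9-dimethyl-2-(prop-1-en-2-yl)deca-4,8-dien-1-ol F3. Tf2O and 2,6-lutidine (CH2Cl2, −78 °C) convert it into (2R,4E)-5,9-dimethyl-2-(prop-1-en-2-yl)deca-4,8-dien-1-yl trifluoromethanesulfonate F4, which is used at once.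

The dianion of 8 (LiN(SiMe3)2, THF, 0 °C) is C-alkylated by F4 at a prenyl-bearing ring carbon (alkylative dearomatisation). This should give 3,5-dihydroxy-6-[(2S,4E)-5,9-dimethyl-2-(prop-1-en-2-yl)deca-4,8-dien-1-yl]-4,6-bis(3-methylbut-2-en-1-yl)-2-[3-(prop-2-en-1-yloxy)benzoyl]cyclohexa-2,4-dien-1-one F5, the epimer whose ring quaternary carbon is configured as C5 of 17. It should form together with its epimer at that carbon, because the remote C7 centre cannot direct the new quaternary centre. The side-chain descriptor changes from R to S only because the ring-bearing CH2 now ranks below the isopropenyl group; the centre itself is untouched.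

Formic acid at room temperature protonates the isopropenyl group, and the C8 cation is captured by C1. This acid-mediated cation–enol cyclisation is a known way to close bicyclo[3.3.1]nonane-2,4,9-triones from dearomatised acylphloroglucinols. It should give the 3′-O-allyl ether of 17 F6, whose configuration follows directly from C5 and C7 of F5. The epimer of F5 leads to a diastereomeric bicycle that is removed by chromatography at this stage. Protonation of the prenyl and geranyl alkenes, with chroman formation or formate addition, has to be held back by short reaction times. Deallylation of F6 under the conditions of step 6 gives 17.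

Step 3. The first prenylation may run on to the diprenyl ketone while starting ketone is left over, and O-alkylation may compete with C-alkylation, so that 7 has to be taken out of a statistical mixture. The fallback sets out from 5 and comes back at 7, and it replaces phenolate alkylation under base by electrophilic aromatic substitution under acid. 5 is treated with one equivalent of 2-methylbut-3-en-2-ol and BF3·OEt2 in dioxane at room temperature (Friedel–Crafts prenylation through the prenyl cation). This cannot leave an O-prenyl ether, and the aryl allyl ether should not rearrange at this temperature. The reaction is stopped at partial conversion, before the ortho-prenylphenol closes to a chroman. 7 is separated from recovered 5, which is recycled.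

Step 6. The allyl group may pass from palladium to the prenyl-bearing enol carbon (the later C1) or to an enol oxygen of the trione instead of to morpholine, and the electron-rich enolate may be oxidised by traces of air in the basic medium. The fallback sets out from 1 and comes back at 10 with no protecting group at all.

The Hoesch reaction of step 2 is run on 1 itself with 3 (ZnCl2, HCl gas, Et2O, 0 °C) and should give (3-hydroxyphenyl)(2,4,6-trihydroxyphenyl)methaniminium chloride F7. Hot water hydrolyses F7 to (3-hydroxyphenyl)(2,4,6-trihydroxyphenyl)methanone F8. F8 is then prenylated three times in succession with 6, one equivalent at a time, in aqueous KOH at 0 °C. The base is added in portions and limited to what the acylphloroglucinol and trione enols consume (pH near 9), so that the isolated phenol, the weakest acid present, stays largely protonated. The first alkylation should give (3-hydroxyphenyl)[2,4,6-trihydroxy-3-(3-methylbut-2-en-1-yl)phenyl]methanone F9, and the second (3-hydroxyphenyl)[2,4,6-trihydroxy-3,5-bis(3-methylbut-2-en-1-yl)phenyl]methanone F10. The third, dearomatising alkylation gives 10 directly. Any 3′-O-prenyl ether that still forms is removed by chromatography.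

**Further compounds**

F1 | step 9 | (4R)-4-benzyl-3-(3-methylbut-2-enoyl)-1,3-oxazolidin-2-one | CC(C)=CC(=O)N1[C@H](Cc2ccccc2)COC1=O
F2 | step 9 | (4R)-4-benzyl-3-[(2R,4E)-5,9-dimethyl-2-(prop-1-en-2-yl)deca-4,8-dienoyl]-1,3-oxazolidin-2-one | CC(C)=CCC/C(C)=C/C[C@H](C(C)=C)C(=O)N1[C@H](Cc2ccccc2)COC1=O
F3 | step 9 | (2R,4E)-5,9-dimethyl-2-(prop-1-en-2-yl)deca-4,8-dien-1-ol | CC(C)=CCC/C(C)=C/C[C@H](C(C)=C)CO
F4 | step 9 | (2R,4E)-5,9-dimethyl-2-(prop-1-en-2-yl)deca-4,8-dien-1-yl trifluoromethanesulfonate | CC(C)=CCC/C(C)=C/C[C@H](C(C)=C)COS(=O)(=O)C(F)(F)F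
F5 | step 9 | 3,5-dihydroxy-6-[(2S,4E)-5,9-dimethyl-2-(prop-1-en-2-yl)deca-4,8-dien-1-yl]-4,6-bis(3-methylbut-2-en-1-yl)-2-[3-(prop-2-en-1-yloxy)benzoyl]cyclohexa-2,4-dien-1-one, ring quaternary carbon configured as C5 of 17 | CC(C)=CCC/C(C)=C/C[C@H](C(C)=C)C[C@]1(CC=C(C)C)C(O)=C(CC=C(C)C)C(O)=C(C(=O)c2cccc(OCC=C)c2)C1=O
F6 | step 9 | 3′-O-allyl ether of 17, (1S,5S,7S)-7-[(2E)-3,7-dimethylocta-2,6-dien-1-yl]-4-hydroxy-8,8-dimethyl-1,5-bis(3-methylbut-2-en-1-yl)-3-[3-(prop-2-en-1-yloxy)benzoyl]bicyclo[3.3.1]non-3-ene-2,9-dione | CC(C)=CCC/C(C)=C/C[C@H]1C[C@]2(CC=C(C)C)C(=O)[C@@](CC=C(C)C)(C(=O)C(C(=O)c3cccc(OCC=C)c3)=C2O)C1(C)C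
F0 | step 3 | none | none
F7 | step 6 | (3-hydroxyphenyl)(2,4,6-trihydroxyphenyl)methaniminium chloride | [NH2+]=C(c1cccc(O)c1)c1c(O)cc(O)cc1O.[Cl-]
F8 | step 6 | (3-hydroxyphenyl)(2,4,6-trihydroxyphenyl)methanone | O=C(c1cccc(O)c1)c1c(O)cc(O)cc1O
F9 | step 6 | (3-hydroxyphenyl)[2,4,6-trihydroxy-3-(3-methylbut-2-en-1-yl)phenyl]methanone | O=C(c1cccc(O)c1)c1c(O)cc(O)c(CC=C(C)C)c1O
F10 | step 6 | (3-hydroxyphenyl)[2,4,6-trihydroxy-3,5-bis(3-methylbut-2-en-1-yl)phenyl]methanone | O=C(c1cccc(O)c1)c1c(O)c(CC=C(C)C)c(O)c(CC=C(C)C)c1O
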